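**Remarks on the chemistry (conventions and one assumption)**

- Labdane numbering is used throughout: C1–C10 for the decalin, C11–C16 for the side chain, C17 on C8, C20 on C10. α is the face of ring B that carries the C10 methyl in the target as drawn; β is the opposite face, that of H-5.
- Assumption: (S)-t-Bu-PHOX is taken to give the (S)-configured ketone 4, the sense it shows with simpler 2-alkylcyclohexanone enol carbonates. If the sense were opposite, the (R)-ligand would be used.

## Analysis of the target

Compound 28 is a labdane-type diterpenoid of the enantiomeric series. It is a trans-fused decalin (rings A and B) with a gem-dimethyl group on C4, an angular methyl on C10 and a (2Z)-3-methylpenta-2,4-dienyl chain on C9. Six contiguous stereocentres run from C5 to C10 (5R,6S,7R,8R,9S,10R). With the C10 methyl α, H-5 is β and every ring-B substituent is equatorial: 6-OH β, 7-OAc α, 8-OH β (the C8 methyl is axial, α, syn to the C10 methyl) and the C9 chain α. The sensitive parts are the Z-configured conjugated diene (acid can isomerise it or make the 8-hydroxyl add to C13), the tertiary alcohol, and the lone acetate between two free hydroxyls, which can migrate under base. The difficulty lies in the quaternary C10 beside the tertiary C9 and the fully substituted C8, in three neighbouring oxygens that must end in three different states, and in the trisubstituted Z-alkene. The plan rests on the position of C9 between the quaternary C10 and C8: when C5–C7 is held as a 5-en-7-one, C8 is an enolate carbon and can add to a C9=C11 acrylate attached to C10, which makes C8–C9 and closes ring B. The C7 carbonyl is then used in turn to bring in O8, H-5, O6 and the C7 carbinol, each at the only position open at that stage.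

## Retrosynthetic reasoning

**Diene (C13–C14).** The Z-diene is the most fragile part of 28, so it is made last. Cutting C13–C14 gives the (Z)-vinyl iodide 26 and the vinyl stannane 27. A Stille coupling runs under neutral conditions, keeps the alkene geometry and tolerates the free hydroxyls and the acetate.

**Oxygen pattern (26 back to 24).** Compound 26 comes from 25 by removal of the O6 silyl group, and 25 from 24 by acetylation. In 24 only O7 can be acylated: O6 is silylated and O8 is tertiary. The silyl group is removed while the side chain is still a robust vinyl iodide, so the diene never meets fluoride or acid.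

**C12=C13.** Cutting the alkene of 24 leads to the lactol 22 and the two-carbon phosphonium salt 23. An iodo-olefination of the Stork–Zhao type sets the Z geometry and installs the iodine that step 19 needs. Lactol 22 comes from lactone 21 by partial reduction. The lactone ties O8 and C12 together through all the redox steps on ring B.

**C7 carbinol and O6.** Alcohol 21 comes from ketone 20 by hydride delivery to the β face. Ketone 20 is the silyl ether of ketol 19, which comes from 17 through its silyl enol ether 18 by Rubottom oxidation. In 17 C6 is the only enolisable carbon because C8 is quaternary.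

**H-5.** Ketone 17 comes from enone 16 by hydrogenation. The three axial methyl groups on the α face should force hydrogen onto the β face and so give the trans ring fusion.

**O8.** Lactone 16 comes from hydroxy ester 15, and 15 from the ring-closure product 13 through the silyl dienol ether 14. In 13 C8 is the only enolisable carbon because C6 is vinylic and C4 and C10 are quaternary.

**Key disconnection (C8–C9).** Cutting C8–C9 of 13 opens ring B to the ethyl enone–acrylate 12. Forward, the C8 enolate adds to C9 of the acrylate. The new centre C9 is set relative to C10. Only the geometric isomer with C7 cis to C10 can cyclise, so the isomer mixture 11 has to be channelled through 12.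

**Precursor assembly.** Mixture 11 comes from the propargylic alcohol 10 by Meyer–Schuster rearrangement (C5=C6 and C7=O). Enoate 10 comes from aldehyde 8 and phosphonate 9 (C9=C11). Aldehyde 8 comes from 7 by oxidative cleavage of the propenyl group. Alcohol 7 comes from ketone 5 and but-1-yne 6 (C5–C6). Ketone 5 is the alkene-migration product of 4. Ketone 4 comes from the enol carbonate 3 by decarboxylative asymmetric allylation, which sets C10, and 3 from the commercial ketone 1 and chloroformate 2. Ring A is bought, and C10 is the only stereocentre set by a catalyst.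

## Alternatives that were turned down

**Alternative 1:** Cut C5–C6 and C1–C10, so that both rings come from the acyclic triene A1. Forward, SnCl4 ionises the (Z)-allylic alcohol. The (E)-C5=C10 alkene attacks the C6 end of the allyl cation (ring B), and the C10 cation is taken up at the silicon-bearing carbon of the (Z)-vinylsilane (ring A) to give diene A2.
- For: two rings, the trans fusion and C5/C10 are made in one step from a chain that already carries C11–C12 with its oxygen. On ring-forming economy this is stronger than the chosen plan.
- Against: A1 needs three alkenes of defined geometry and an acyclic stereocentre (C9) that alone has to relay the absolute configuration. A2 carries no oxygen at C6, C7 or C8, only a C7=C8 alkene. Dihydroxylation of that alkene gives a cis-7,8-diol where 28 needs trans. C6 would need a separate allylic oxidation and the C1=C2 alkene a selective reduction.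
- Comparison: the chosen plan gives up the double ring closure. In return C7 is at the right oxidation level from the moment ring B forms, and every later oxygen enters at a position without a competitor.

**Alternative 2:** Cut C9–C10 with cleavage of C6–O, an Ireland–Claisen ring contraction of the δ-lactone A3. Forward, KN(SiMe3)2 and Et3SiCl give the silyl ketene acetal, which on heating bonds C9 to C10 of the cyclohexenyl group as C6–O breaks, giving acid A4.
- For: the quaternary C10 and C9 are formed together with chirality transfer from C6, and O8 arrives in the key step, which the chosen plan cannot match.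
- Against: the endocyclic ketene acetal enforces a boat transition state, which puts the carboxyl anti to the C10 methyl, so A4 is the C9 epimer and must be inverted. A4 stops at C11 and needs a one-carbon homologation before the diene can be built. C7 is a methylene and needs an allylic oxidation. A3 must first be made as one enantiomer with two stereocentres.
- Comparison: the chosen plan delivers C9 in the needed configuration, C11 and C12 together, and C7 already oxidised, and it sets C10 by catalysis on a bought ring.

**Alternative 3:** Cut C8–C9 and C5–C10, a catalytic asymmetric Diels–Alder reaction of diene A5 with enal A6. Forward, a chiral oxazaborolidinium acid activates A6, which adds across A5 to close ring B as the endo adduct A7.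
- For: it is convergent, the catalyst sets the absolute configuration, four stereocentres form in one step, and O7 is present as a silyl enol ether. In convergence and in stereocentres per step it is stronger than the chosen plan.
- Against: the C5–C10 bond joins a forming quaternary carbon of an α-methyl enal to a diene terminus that carries a tertiary alkyl group, a severe steric load on a weak dienophile class. The endo rule puts the C5 chain cis to the formyl group, that is H-5 on the face of the C10 methyl, so C5 would have to be reset later. Ring A must still be closed and reduced. The C7 ketone from A7 is enolisable at both C6 and C8.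
- Comparison: the chosen plan buys ring A, asks the catalyst for C10 only, on a substrate class where that reaction is established, and lets C9 follow from C10 in the ring closure.

Key step: step 8

## Route

**Step 1**
Reactants: 1 2,2,6-trimethylcyclohexan-1-one; 2 allyl chloroformate
Product: 3 allyl 2,6,6-trimethylcyclohex-1-en-1-yl carbonate
Conditions: LiN(SiMe3)2, THF, 0 °C; then 2, −78 °C → rt
Reagents that add atoms: none
Why: Only C6 carries an α-hydrogen, so enolisation is regiospecific, and the hindered tetrasubstituted lithium enolate is acylated on oxygen by the chloroformate (enol carbonate formation).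

**Step 2**
Reactants: 3 allyl 2,6,6-trimethylcyclohex-1-en-1-yl carbonate
Product: 4 (2S)-2-allyl-2,6,6-trimethylcyclohexan-1-one
Conditions: Pd2(dba)3 (cat.), (S)-t-Bu-PHOX (cat.), THF, 25 °C
Reagents that add atoms: none
Why: Decarboxylative asymmetric allylic alkylation (Tsuji type): zerovalent palladium ionises the carbonate, CO2 is lost, and the enolate and allyl group combine within the chiral Pd–PHOX complex, whose ligand selects the enolate face and so sets the quaternary C10.

**Step 3**
Reactants: 4 (2S)-2-allyl-2,6,6-trimethylcyclohexan-1-one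
Product: 5 (2S)-2,6,6-trimethyl-2-[(1E)-prop-1-en-1-yl]cyclohexan-1-one
Conditions: RuHCl(CO)(PPh3)3 (cat.), toluene, 80 °C
Reagents that add atoms: none
Why: Ruthenium-hydride alkene migration (hydrometalation, then β-hydride elimination) moves the terminal alkene one position to the more stable (E)-propenyl group; it cannot go further because C10 is quaternary, and C10 is untouched.

**Step 4**
Reactants: 5 (2S)-2,6,6-trimethyl-2-[(1E)-prop-1-en-1-yl]cyclohexan-1-one; 6 but-1-yne
Product: 7 (2S)-1-(but-1-yn-1-yl)-2,6,6-trimethyl-2-[(1E)-prop-1-en-1-yl]cyclohexan-1-ol (both epimers at the carbinol carbon C5)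
Conditions: 6, n-BuLi, THF, −78 °C; CeCl3, −78 °C; then 5, −78 → 0 °C
Reagents that add atoms: none
Why: 1,2-Addition of an alkynyl-lithium/cerium reagent to a ketone that cannot enolise; the slim sp nucleophile should pass between the two flanking quaternary carbons, and the C5 epimer mixture is of no consequence because C5 becomes sp2 in step 7.

**Step 5**
Reactants: 7 (2S)-1-(but-1-yn-1-yl)-2,6,6-trimethyl-2-[(1E)-prop-1-en-1-yl]cyclohexan-1-ol
Product: 8 (1R)-2-(but-1-yn-1-yl)-2-hydroxy-1,3,3-trimethylcyclohexane-1-carbaldehyde (both epimers at C5)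
Conditions: O3, CH2Cl2/MeOH, −78 °C, to the first persistence of ozone; then Me2S, −78 °C → rt
Reagents that add atoms: ozone, [O-][O+]=O
Why: Ozonolysis with reductive work-up; the 1,2-disubstituted alkene reacts far faster than the internal alkyne, so careful dosing should cleave only the propenyl group and leave the C9 aldehyde on C10.

**Step 6**
Reactants: 8 (1R)-2-(but-1-yn-1-yl)-2-hydroxy-1,3,3-trimethylcyclohexane-1-carbaldehyde; 9 trimethyl phosphonoacetate
Product: 10 methyl (2E)-3-[(1S)-2-(but-1-yn-1-yl)-2-hydroxy-1,3,3-trimethylcyclohexyl]prop-2-enoate (both epimers at C5)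
Conditions: 9, LiCl, DBU, MeCN, 0 °C → rt
Reagents that add atoms: none
Why: Horner–Wadsworth–Emmons olefination under Masamune–Roush conditions; the weak amine base does not deprotonate the tertiary alcohol, so retro-aldol opening of the β-hydroxy aldehyde is avoided, and the stabilised phosphonate gives the (E)-enoate.

**Step 7**
Reactants: 10 methyl (2E)-3-[(1S)-2-(but-1-yn-1-yl)-2-hydroxy-1,3,3-trimethylcyclohexyl]prop-2-enoate
Product: 11 methyl (2E)-3-[(1S)-1,3,3-trimethyl-2-(2-oxobutylidene)cyclohexyl]prop-2-enoate, as a mixture of the two geometric isomers at the exocyclic C5=C6 bond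
Conditions: Ph3PAuNTf2 (cat.), MeOH (1 equiv), toluene, rt → 50 °C
Reagents that add atoms: none
Why: Meyer–Schuster rearrangement under monovalent gold catalysis: the hydroxyl formally shifts from C5 to C7 through an allenol that tautomerises to the enone; the competing Rupe pathway is closed because C4 and C10 carry no hydrogen, the electron-poor acrylate does not engage the activated alkyne, and the C5=C6 geometry is left uncontrolled on purpose.

**Step 8**
Reactants: 11 methyl (2E)-3-[(1S)-1,3,3-trimethyl-2-(2-oxobutylidene)cyclohexyl]prop-2-enoate (isomer mixture)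
Product: 13 methyl 2-[(1R,2R,8aS)-2,5,5,8a-tetramethyl-3-oxo-1,2,3,5,6,7,8,8a-octahydronaphthalen-1-yl]acetate, via (Z)-enone isomer 12 (not isolated)
Conditions: KOt-Bu (0.3 equiv), THF/t-BuOH, 0 °C → rt, 0.02 M, 365 nm irradiation until 11 is consumed
Reagents that add atoms: none
Why: The alkoxide reversibly deprotonates C8, the only enolisable carbon of either isomer (C4 and C10 are quaternary, so there is no γ-hydrogen), giving a cross-conjugated potassium dienolate. In the (Z)-isomer 12, where C7 is cis to C10, C8 reaches the β-carbon C9 of the (E)-acrylate and adds to it, forming C8–C9 and closing ring B in a 6-(enolendo)-exo-trig mode that the Baldwin rules for enolates allow; the ester enolate is then protonated by t-BuOH, which returns the base. The closest known reaction type is the alkoxide-mediated intramolecular Michael addition of a ketone enolate to an α,β-unsaturated ester. The (E)-isomer cannot reach C9, but 365 nm light excites the enone n→π* band and interconverts the two isomers through the twisted excited state, so the whole mixture should drain through 12. C9 is set relative to the fixed C10: the chair of ring A holds the C10 methyl pseudo-axial in the forming half-chair, and the acrylate is expected to lie pseudo-equatorial, pointing away from the dienolate, which places the acetate arm cis to the C10 methyl. Because the addition can revert through the ester enolate, a wrongly closed C9 epimer has a path back, although the thermodynamic preference at this centre is judged to be modest. C8 forms with its methyl pseudo-equatorial and trans to the arm (from the enolate with methyl cis to oxygen, and in any case by epimerisation), and this centre is provisional because step 9 makes it planar again. The step needs C- over O-alkylation (O-attack is reversible) and ring closure over intermolecular addition, which dilution secures.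

**Step 9**
Reactants: 13 methyl (8R,9R,10S)-7-oxo-13,14,15,16-tetranorlabd-5-en-12-oate (the octahydronaphthalenyl acetate of step 8)
Product: 15 methyl (8R,9S,10S)-8-hydroxy-7-oxo-13,14,15,16-tetranorlabd-5-en-12-oate (8-OH β; C8 methyl α), via trimethylsilyl dienol ether 14 (not isolated)
Conditions: TMSOTf, Et3N, CH2Cl2, 0 °C; then mCPBA, NaHCO3, CH2Cl2, −20 °C; then aq. citric acid, THF, rt
Reagents that add atoms: trimethylsilyl triflate (silyl group of 14 only), C[Si](C)(C)OS(=O)(=O)C(F)(F)F; mCPBA, OOC(=O)c1cccc(Cl)c1
Why: Rubottom oxidation: soft enolisation can only go toward C8 and leaves the ester alone; the peracid epoxidises the electron-rich C7=C8 bond of 14 on the β face, away from the pseudo-axial C10 methyl, and silyl transfer followed by mild acid releases the tertiary ketol with O8 β and the C8 methyl α.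

**Step 10**
Reactants: 15 methyl (8R,9S,10S)-8-hydroxy-7-oxo-13,14,15,16-tetranorlabd-5-en-12-oate
Product: 16 (8R,9S,10S)-7-oxo-13,14,15,16-tetranorlabd-5-en-12,8-olide (trans-fused γ-lactone between O8 and C12)
Conditions: p-TsOH·H2O (cat.), toluene, 80 °C
Reagents that add atoms: none
Why: Acid-catalysed lactonisation: the β 8-hydroxyl and the α acetate arm on C9 are trans-diequatorial neighbours and close to the trans-fused five-membered lactone with loss of methanol, which masks O8 and C12 together; a cation at C8 is disfavoured by the adjacent carbonyl, so dehydration is not expected.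

**Step 11**
Reactants: 16 (8R,9S,10S)-7-oxo-13,14,15,16-tetranorlabd-5-en-12,8-olide
Product: 17 (5R,8R,9S,10R)-7-oxo-13,14,15,16-tetranorlabdan-12,8-olide (H-5 β, trans-decalin)
Conditions: H2 (4 atm), 10% Pd/C, EtOAc, rt
Reagents that add atoms: none
Why: Heterogeneous hydrogenation of the enone C=C; the α face is screened by the axial methyl groups on C4, C8 and C10, so hydrogen should be delivered to C5 and C6 from the β face, which sets H-5 anti to the C10 methyl.

**Step 12**
Reactants: 17 (5R,8R,9S,10R)-7-oxo-13,14,15,16-tetranorlabdan-12,8-olide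
Product: 19 (5R,6S,8R,9S,10R)-6-hydroxy-7-oxo-13,14,15,16-tetranorlabdan-12,8-olide (6-OH β, equatorial), via trimethylsilyl enol ether 18 (not isolated)
Conditions: TMSOTf, Et3N, CH2Cl2, 0 °C → rt; then mCPBA, NaHCO3, CH2Cl2, −20 °C; then aq. citric acid, THF, rt
Reagents that add atoms: trimethylsilyl triflate (silyl group of 18 only), C[Si](C)(C)OS(=O)(=O)C(F)(F)F; mCPBA, OOC(=O)c1cccc(Cl)c1
Why: Second Rubottom oxidation: with C8 quaternary the ketone can enolise only toward C6, and the peracid attacks the C6=C7 enol ether from the β face because three axial methyl groups block the α face, giving the equatorial 6β-hydroxyl.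

**Step 13**
Reactants: 19 (5R,6S,8R,9S,10R)-6-hydroxy-7-oxo-13,14,15,16-tetranorlabdan-12,8-olide
Product: 20 (5R,6S,8R,9S,10R)-6-(tert-butyldimethylsilyloxy)-7-oxo-13,14,15,16-tetranorlabdan-12,8-olide
Conditions: TBSOTf, 2,6-lutidine, CH2Cl2, −78 → 0 °C
Reagents that add atoms: tert-butyldimethylsilyl triflate, CC(C)(C)[Si](C)(C)OS(=O)(=O)C(F)(F)F
Why: Silylation of a hindered secondary alcohol with a silyl triflate and a weak, non-nucleophilic base that does not enolise the ketol; O6 is blocked so that O7 can later be acylated alone.

**Step 14**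
Reactants: 20 (5R,6S,8R,9S,10R)-6-(tert-butyldimethylsilyloxy)-7-oxo-13,14,15,16-tetranorlabdan-12,8-olide
Product: 21 (5R,6S,7R,8R,9S,10R)-6-(tert-butyldimethylsilyloxy)-7-hydroxy-13,14,15,16-tetranorlabdan-12,8-olide (7-OH α, equatorial)
Conditions: NaBH4, MeOH/THF, −20 → 0 °C
Reagents that add atoms: none
Why: Borohydride reduction of the ketone; the small hydride attacks axially from the β face because the equatorial approach is blocked by the axial C8 methyl, giving the equatorial 7α-alcohol, and the γ-lactone is not reduced at this temperature.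

**Step 15**
Reactants: 21 (5R,6S,7R,8R,9S,10R)-6-(tert-butyldimethylsilyloxy)-7-hydroxy-13,14,15,16-tetranorlabdan-12,8-olide
Product: 22 (5R,6S,7R,8R,9S,10R)-6-(tert-butyldimethylsilyloxy)-8,12-epoxy-13,14,15,16-tetranorlabdane-7,12-diol (lactol, both C12 epimers)
Conditions: i-Bu2AlH (3 equiv), CH2Cl2, −78 °C; aq. potassium sodium tartrate
Reagents that add atoms: none
Why: Partial reduction of the lactone; the aluminium hemiacetal is stable at −78 °C and gives the lactol on work-up, and one extra equivalent of hydride is consumed by the free 7-hydroxyl.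

**Step 16**
Reactants: 22 (5R,6S,7R,8R,9S,10R)-6-(tert-butyldimethylsilyloxy)-8,12-epoxy-13,14,15,16-tetranorlabdane-7,12-diol; 23 ethyltriphenylphosphonium iodide
Product: 24 (5R,6S,7R,8R,9S,10R,12Z)-6-(tert-butyldimethylsilyloxy)-13-iodo-14,15-dinorlabd-12-ene-7,8-diol
Conditions: 23 (excess), n-BuLi, THF, 0 °C; I2, −78 °C; NaN(SiMe3)2, −20 °C; then 22, −78 → −20 °C
Reagents that add atoms: iodine, [I][I]
Why: Stork–Zhao-type Wittig olefination with the α-iodo ylide Ph3P=C(I)CH3 made in the flask; the lactol reacts through its hydroxy-aldehyde form, the kinetically controlled oxaphosphetane pathway of this ylide gives the (Z)-iodoalkene with iodine cis to C11, and the excess of ylide covers the acidic hydroxyls.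

**Step 17**
Reactants: 24 (5R,6S,7R,8R,9S,10R,12Z)-6-(tert-butyldimethylsilyloxy)-13-iodo-14,15-dinorlabd-12-ene-7,8-diol
Product: 25 (5R,6S,7R,8R,9S,10R,12Z)-6-(tert-butyldimethylsilyloxy)-8-hydroxy-13-iodo-14,15-dinorlabd-12-en-7-yl acetate
Conditions: Ac2O, pyridine, DMAP (cat.), CH2Cl2, rt
Reagents that add atoms: acetic anhydride, CC(=O)OC(C)=O
Why: DMAP-catalysed acylation of the secondary 7-hydroxyl; the tertiary, hindered 8-hydroxyl does not react under these conditions and O6 is silylated, so the acetate can only go to O7.

**Step 18**
Reactants: 25 (5R,6S,7R,8R,9S,10R,12Z)-6-(tert-butyldimethylsilyloxy)-8-hydroxy-13-iodo-14,15-dinorlabd-12-en-7-yl acetate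
Product: 26 (5R,6S,7R,8R,9S,10R,12Z)-6,8-dihydroxy-13-iodo-14,15-dinorlabd-12-en-7-yl acetate
Conditions: HF·pyridine, pyridine, THF, 0 °C → rt
Reagents that add atoms: none
Why: Fluoride cleavage of the Si–O bond under weakly acidic, buffered conditions, which avoid base-induced acetyl migration from O7; the vinyl iodide is inert to this reagent, which is why the silyl group is removed before the acid-sensitive diene exists.

**Step 19**
Reactants: 26 (5R,6S,7R,8R,9S,10R,12Z)-6,8-dihydroxy-13-iodo-14,15-dinorlabd-12-en-7-yl acetate; 27 tributyl(vinyl)stannane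
Product: 28 (5R,6S,7R,8R,9S,10R,12Z)-6,8-dihydroxylabda-12,14-dien-7-yl acetate (CNP0225877.2)
Conditions: Pd2(dba)3 (cat.), AsPh3, NMP, rt → 40 °C, dark
Reagents that add atoms: none
Why: Stille coupling: zerovalent palladium adds oxidatively to the vinyl iodide with retention, the vinyl group is transferred from tin and reductive elimination gives the (12Z)-diene; the neutral conditions leave the two hydroxyls and the acetate untouched.

## Compound list

1 | 2,2,6-trimethylcyclohexan-1-one | CC1CCCC(C)(C)C1=O | starting material
2 | allyl chloroformate | C=CCOC(Cl)=O | starting material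
3 | allyl 2,6,6-trimethylcyclohex-1-en-1-yl carbonate | C=CCOC(=O)OC1=C(C)CCCC1(C)C | intermediate
4 | (2S)-2-allyl-2,6,6-trimethylcyclohexan-1-one | C=CC[C@]1(C)CCCC(C)(C)C1=O | intermediate
5 | (2S)-2,6,6-trimethyl-2-[(1E)-prop-1-en-1-yl]cyclohexan-1-one | C/C=C/[C@]1(C)CCCC(C)(C)C1=O | intermediate
6 | but-1-yne | CCC#C | starting material
7 | (2S)-1-(but-1-yn-1-yl)-2,6,6-trimethyl-2-[(1E)-prop-1-en-1-yl]cyclohexan-1-ol, both carbinol epimers | CCC#CC1(O)C(C)(C)CCC[C@@]1(C)/C=C/C | intermediate
8 | (1R)-2-(but-1-yn-1-yl)-2-hydroxy-1,3,3-trimethylcyclohexane-1-carbaldehyde, both carbinol epimers | CCC#CC1(O)C(C)(C)CCC[C@@]1(C)C=O | intermediate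
9 | trimethyl phosphonoacetate | COC(=O)CP(=O)(OC)OC | starting material
10 | methyl (2E)-3-[(1S)-2-(but-1-yn-1-yl)-2-hydroxy-1,3,3-trimethylcyclohexyl]prop-2-enoate, both carbinol epimers | CCC#CC1(O)C(C)(C)CCC[C@@]1(C)/C=C/C(=O)OC | intermediate
11 | methyl (2E)-3-[(1S)-1,3,3-trimethyl-2-(2-oxobutylidene)cyclohexyl]prop-2-enoate, mixture of both geometric isomers at the exocyclic alkene | CCC(=O)C=C1C(C)(C)CCC[C@@]1(C)/C=C/C(=O)OC | intermediate
12 | methyl (2E)-3-[(1S,2Z)-1,3,3-trimethyl-2-(2-oxobutylidene)cyclohexyl]prop-2-enoate (C7 cis to C10) | CCC(=O)/C=C1/C(C)(C)CCC[C@@]1(C)/C=C/C(=O)OC | intermediate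
13 | methyl 2-[(1R,2R,8aS)-2,5,5,8a-tetramethyl-3-oxo-1,2,3,5,6,7,8,8a-octahydronaphthalen-1-yl]acetate | COC(=O)C[C@@H]1[C@@H](C)C(=O)C=C2C(C)(C)CCC[C@]21C | intermediate
14 | methyl (9S,10S)-7-(trimethylsilyloxy)-13,14,15,16-tetranorlabda-5,7-dien-12-oate | COC(=O)C[C@@H]1C(C)=C(O[Si](C)(C)C)C=C2C(C)(C)CCC[C@]21C | intermediate
15 | methyl (8R,9S,10S)-8-hydroxy-7-oxo-13,14,15,16-tetranorlabd-5-en-12-oate | COC(=O)C[C@@H]1[C@@](C)(O)C(=O)C=C2C(C)(C)CCC[C@]21C | intermediate
16 | (8R,9S,10S)-7-oxo-13,14,15,16-tetranorlabd-5-en-12,8-olide | O=C1C[C@@H]2[C@@](C)(O1)C(=O)C=C3C(C)(C)CCC[C@]32C | intermediate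
17 | (5R,8R,9S,10R)-7-oxo-13,14,15,16-tetranorlabdan-12,8-olide | O=C1C[C@@H]2[C@@](C)(O1)C(=O)C[C@@H]3C(C)(C)CCC[C@]32C | intermediate
18 | (5R,8R,9S,10R)-7-(trimethylsilyloxy)-13,14,15,16-tetranorlabd-6-en-12,8-olide | O=C1C[C@@H]2[C@@](C)(O1)C(O[Si](C)(C)C)=C[C@@H]3C(C)(C)CCC[C@]32C | intermediate
19 | (5R,6S,8R,9S,10R)-6-hydroxy-7-oxo-13,14,15,16-tetranorlabdan-12,8-olide | O=C1C[C@@H]2[C@@](C)(O1)C(=O)[C@@H](O)[C@@H]3C(C)(C)CCC[C@]32C | intermediate
20 | (5R,6S,8R,9S,10R)-6-(tert-butyldimethylsilyloxy)-7-oxo-13,14,15,16-tetranorlabdan-12,8-olide | O=C1C[C@@H]2[C@@](C)(O1)C(=O)[C@@H](O[Si](C)(C)C(C)(C)C)[C@@H]3C(C)(C)CCC[C@]32C | intermediate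
21 | (5R,6S,7R,8R,9S,10R)-6-(tert-butyldimethylsilyloxy)-7-hydroxy-13,14,15,16-tetranorlabdan-12,8-olide | O=C1C[C@@H]2[C@@](C)(O1)[C@H](O)[C@@H](O[Si](C)(C)C(C)(C)C)[C@@H]3C(C)(C)CCC[C@]32C | intermediate
22 | (5R,6S,7R,8R,9S,10R)-6-(tert-butyldimethylsilyloxy)-8,12-epoxy-13,14,15,16-tetranorlabdane-7,12-diol, both C12 epimers | OC1C[C@@H]2[C@@](C)(O1)[C@H](O)[C@@H](O[Si](C)(C)C(C)(C)C)[C@@H]3C(C)(C)CCC[C@]32C | intermediate
23 | ethyltriphenylphosphonium iodide | CC[P+](c1ccccc1)(c1ccccc1)c1ccccc1.[I-] | starting material
24 | (5R,6S,7R,8R,9S,10R,12Z)-6-(tert-butyldimethylsilyloxy)-13-iodo-14,15-dinorlabd-12-ene-7,8-diol | C/C(I)=C/C[C@@H]1[C@@](C)(O)[C@H](O)[C@@H](O[Si](C)(C)C(C)(C)C)[C@@H]2C(C)(C)CCC[C@]21C | intermediate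
25 | (5R,6S,7R,8R,9S,10R,12Z)-6-(tert-butyldimethylsilyloxy)-8-hydroxy-13-iodo-14,15-dinorlabd-12-en-7-yl acetate | C/C(I)=C/C[C@@H]1[C@@](C)(O)[C@H](OC(C)=O)[C@@H](O[Si](C)(C)C(C)(C)C)[C@@H]2C(C)(C)CCC[C@]21C | intermediate
26 | (5R,6S,7R,8R,9S,10R,12Z)-6,8-dihydroxy-13-iodo-14,15-dinorlabd-12-en-7-yl acetate | C/C(I)=C/C[C@@H]1[C@@](C)(O)[C@H](OC(C)=O)[C@@H](O)[C@@H]2C(C)(C)CCC[C@]21C | intermediate
27 | tributyl(vinyl)stannane | C=C[Sn](CCCC)(CCCC)CCCC | starting material
28 | (5R,6S,7R,8R,9S,10R,12Z)-6,8-dihydroxylabda-12,14-dien-7-yl acetate | C=C/C(C)=C\C[C@@H]1[C@@](C)(O)[C@H](OC(C)=O)[C@@H](O)[C@@H]2C(C)(C)CCC[C@]21C | target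

## Step count and least certain steps

Total: 19 steps. Longest linear sequence: 19 steps, from 1 to 28; all other inputs are commercial.

**Step 8 (key step).** The most likely failure is incomplete channelling of the geometric isomers: under prolonged irradiation the 1,4-diene unit of the substrate can undergo di-π-methane rearrangement, and the 4,4-disubstituted cyclohexenone product can undergo photochemical skeletal rearrangement, both of which would erode material before the (E)-isomer is used up. The second concern is erosion of the C9 selectivity, because an axial arm on the half-chair of a 5-en-7-one meets no 1,3-diaxial partner and the thermodynamic bias is therefore small. Fallback: separate isomerisation from ring closure. Mixture 11 is treated with KOt-Bu in the dark, so only the (Z)-component closes to 13. The untouched methyl (2E)-3-[(1S,2E)-1,3,3-trimethyl-2-(2-oxobutylidene)cyclohexyl]prop-2-enoate F1 is recovered, re-equilibrated on its own (the gold and acid conditions of step 7, or 350 nm light with no base and no product present) and sent through the dark cyclisation again. This sets out from 11 and returns at 13.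

**Step 16.** The lactol may open too slowly for an ylide that decomposes above about −20 °C, and the 7-alkoxide formed under these basic conditions can trigger migration of the silyl group from O6 to O7, which would misdirect the later acetylation. Fallback, from 21 back to 24, avoiding both the lactol and the free alkoxide:
- The lactone 21 is opened with MeNH(OMe)·HCl and AlMe3 to the N-methoxy-N-methyl amide of (5R,6S,7R,8R,9S,10R)-6-(tert-butyldimethylsilyloxy)-7,8-dihydroxy-13,14,15,16-tetranorlabdan-12-oic acid F2.
- Both hydroxyls are capped with TMSOTf and 2,6-lutidine to give the 7,8-bis(trimethylsilyl) ether F3.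
- i-Bu2AlH at −78 °C gives the open-chain 6-(tert-butyldimethylsilyloxy)-7,8-bis(trimethylsilyloxy)-13,14,15,16-tetranorlabdan-12-al F4.
- The iodo-olefination on this ordinary aldehyde gives the (12Z)-13-iodo-14,15-dinorlabd-12-ene tris-silyl ether F5.
- Aqueous citric acid in MeOH removes the two trimethylsilyl groups, but not the hindered tert-butyldimethylsilyl ether, and returns 24.

**Step 11.** The enone β-carbon C5 lies between two quaternary carbons, so adsorption on the catalyst may be too slow, and forcing conditions invite hydrogenolysis of the C8–O bond next to the ketone. Fallback: a radical hydrogen-atom-transfer reduction in solution with Mn(dpm)3 (cat.) and PhSiH3 in i-PrOH. It delivers a hydrogen atom to C5 from the open β face and reduces the resulting C6 radical to the ketone, so it does not depend on a metal surface. It sets out from 16 and returns at 17 and creates no new compound (entry F0 below).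

**Step 4.** Addition to a ketone flanked by two quaternary carbons may stall or revert on warming. Fallback: build the butynyl group in two parts. The smallest acetylide, LiC≡CH·H2NCH2CH2NH2 in THF, is added to 5 to give (2S)-1-ethynyl-2,6,6-trimethyl-2-[(1E)-prop-1-en-1-yl]cyclohexan-1-ol F6. Its dianion (n-BuLi, 2.2 equiv, THF/DMPU) is then ethylated on carbon with EtI to give 7.

## Further compounds

F1 | step 8 | methyl (2E)-3-[(1S,2E)-1,3,3-trimethyl-2-(2-oxobutylidene)cyclohexyl]prop-2-enoate | CCC(=O)/C=C1\C(C)(C)CCC[C@@]1(C)/C=C/C(=O)OC
F2 | step 16 | (5R,6S,7R,8R,9S,10R)-6-(tert-butyldimethylsilyloxy)-7,8-dihydroxy-N-methoxy-N-methyl-13,14,15,16-tetranorlabdan-12-amide | CON(C)C(=O)C[C@@H]1[C@@](C)(O)[C@H](O)[C@@H](O[Si](C)(C)C(C)(C)C)[C@@H]2C(C)(C)CCC[C@]21C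
F3 | step 16 | 6-(tert-butyldimethylsilyloxy)-N-methoxy-N-methyl-7,8-bis(trimethylsilyloxy)-13,14,15,16-tetranorlabdan-12-amide, configuration as in F2 | CON(C)C(=O)C[C@@H]1[C@@](C)(O[Si](C)(C)C)[C@H](O[Si](C)(C)C)[C@@H](O[Si](C)(C)C(C)(C)C)[C@@H]2C(C)(C)CCC[C@]21C
F4 | step 16 | 6-(tert-butyldimethylsilyloxy)-7,8-bis(trimethylsilyloxy)-13,14,15,16-tetranorlabdan-12-al, configuration as in F2 | O=CC[C@@H]1[C@@](C)(O[Si](C)(C)C)[C@H](O[Si](C)(C)C)[C@@H](O[Si](C)(C)C(C)(C)C)[C@@H]2C(C)(C)CCC[C@]21C
F5 | step 16 | (12Z)-6-(tert-butyldimethylsilyloxy)-13-iodo-7,8-bis(trimethylsilyloxy)-14,15-dinorlabd-12-ene, configuration as in 24 | C/C(I)=C/C[C@@H]1[C@@](C)(O[Si](C)(C)C)[C@H](O[Si](C)(C)C)[C@@H](O[Si](C)(C)C(C)(C)C)[C@@H]2C(C)(C)CCC[C@]21C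
F0 | step 11 | none | none
F6 | step 4 | (2S)-1-ethynyl-2,6,6-trimethyl-2-[(1E)-prop-1-en-1-yl]cyclohexan-1-ol, both carbinol epimers | C#CC1(O)C(C)(C)CCC[C@@]1(C)/C=C/C
A1 | alternative 1 | (2Z,4S,5E,9Z)-4-[2-(tert-butyldiphenylsilyloxy)ethyl]-3,5,7,7-tetramethyl-10-(trimethylsilyl)deca-2,5,9-trien-1-ol (trimethylsilyl assumed for the vinylsilane) | OC/C=C(C)\[C@@H](CCO[Si](c1ccccc1)(c1ccccc1)C(C)(C)C)/C(C)=C/C(C)(C)C/C=C\[Si](C)(C)C
A2 | alternative 1 | 12-(tert-butyldiphenylsilyloxy)-13,14,15,16-tetranorlabda-1,7-diene of the enantiomeric series (C5, C9, C10 as in 28) | CC(C)(C)[Si](OCC[C@@H]1C(C)=CC[C@@H]2C(C)(C)CC=C[C@]21C)(c1ccccc1)c1ccccc1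
A3 | alternative 2 | 4-methyl-4-(triethylsilyloxy)-6-(2,6,6-trimethylcyclohex-1-en-1-yl)oxan-2-one, methyl and cyclohexenyl cis | O=C1C[C@@](C)(O[Si](CC)(CC)CC)C[C@@H](O1)C2=C(C)CCCC2(C)C
A4 | alternative 2 | 8-(triethylsilyloxy)drim-5-en-11-oic acid of the enantiomeric series, C9 epimer (carboxyl anti to the C10 methyl) | OC(=O)[C@H]1[C@@](C)(O[Si](CC)(CC)CC)CC=C2C(C)(C)CCC[C@]21C
A5 | alternative 3 | tert-butyl{[(2Z,4E)-6,6-dimethylnona-2,4,8-trien-3-yl]oxy}dimethylsilane | C/C=C(O[Si](C)(C)C(C)(C)C)/C=C/C(C)(C)CC=C
A6 | alternative 3 | (2E)-2-methyl-5-(triisopropylsilyloxy)pent-2-enal | O=C/C(C)=C/CCO[Si](C(C)C)(C(C)C)C(C)C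
A7 | alternative 3 | 4-(tert-butyldimethylsilyloxy)-1,3-dimethyl-6-(2-methylpent-4-en-2-yl)-2-[2-(triisopropylsilyloxy)ethyl]cyclohex-4-ene-1-carbaldehyde, endo adduct | CC(C)[Si](OCC[C@@H]1[C@@H](C)C(O[Si](C)(C)C(C)(C)C)=C[C@@H](C(C)(C)CC=C)[C@@]1(C)C=O)(C(C)C)C(C)C
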